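## The problem

The target 12 is 5,7,4'-trihydroxy-3,6,8-trimethoxyflavone. It is a 4H-chromen-4-one whose benzo ring (ring A, C4a to C8a) carries an oxygen on every free carbon, whose pyranone (ring C) carries a methoxy group at C3, and whose C2 carries a 4-hydroxyphenyl group (ring B). It has no stereocenter, so the problem is purely one of constitution: which of the six oxygens are methylated (C3, C6, C8) and which are free (C5, C7, C4'). Ring A is hexasubstituted and its OH and OMe groups alternate, so a late unselective methylation or demethylation cannot give the pattern. The free polyphenol is easily oxidised. The C3 and C6 methyl ethers sit beside the C4 carbonyl and the chelated C5 hydroxyl, where Lewis acids can remove them, so the phenols must be unmasked last under conditions that spare methyl ethers. The feature that opens a short route is that C6–OMe, C7–O and C8–OMe form the 3,5-dimethoxy-4-oxy (syringyl) pattern of acetosyringone, with C4a as the acyl-bearing carbon. In that ketone the two positions ortho to the acyl carbon are equivalent C–H bonds: one can become C8a by C–O bond formation to O1, and the other becomes C5, peri to the C4 carbonyl, which can direct its later oxygenation.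

## Retrosynthesis

Flavone numbering is used throughout (O1, C2, C3, C4, C4a, C5 to C8, C8a; ring B primed).

**12 from 11.** The two O–isopropyl bonds at O7 and O4' are cut last. Isopropyl is preferred to benzyl, whose benzylic C–H bonds are exposed at an anode and to a hypervalent iodine oxidant in acid, and to methyl, which could not be told apart from the three methyl ethers that must stay. Precursor 11 has the full skeleton and oxygenation with two masked phenols. The forward step must cleave secondary alkyl aryl ethers while leaving the methyl ethers intact.

**11 from 9.** The C5–O bond is cut, leaving flavone 9 with a single ring A C–H. Carrying the C5 oxygen from the start would require a ring A ketone that is not commercial and would put a fourth donor on the ring that has to survive the anodic step. Making the bond late uses the C4 carbonyl as a built-in directing group for the only C–H that ring A has left. The forward step is a carbonyl-directed C–H oxygenation that passes through trifluoroacetate 10.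

**9 from 8.** The O1–C8a bond is cut, opening ring C to the acyclic 2-methoxy-1,3-diketone 8. The usual cut for a flavone, O1–C2 by cyclodehydration, needs a ring A ketone that already has an ortho hydroxyl group; the syringyl series offers no such commercial compound. Cutting O1–C8a lets the symmetric ketone serve directly. The forward step must remove two electrons and two protons, oxidise ring A in preference to ring B, and join the diketone oxygen to the ortho carbon.

**8 from 7 and 6.** The C3–OMe bond is cut to diazo diketone 7, and the diazo group is traced to the methylene of diketone 6. The alternative of starting from an α-methoxy ketone needs a separate synthesis of that ketone, and its acylation tends to go on oxygen. Diketone 6 has no heteroatom on the central carbon and is a standard Claisen product. The forward steps are diazo transfer and carbenoid O–H insertion into methanol.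

**6 from 3 and 5.** The C2–C3 bond is cut by a crossed Claisen condensation between methyl ketone 3 (ring A) and ester 5 (ring B). The reverse polarity is possible, but this one uses acetosyringone as the syringyl source. Both fragments are single benzene rings. The forward step needs only an enolisable ketone and a non-enolisable ester.

**3 from 1 and 2; 5 from 4 and 2.** The isopropyl ethers are cut to acetosyringone 1, methyl 4-hydroxybenzoate 4 and 2-bromopropane 2, all commercial. The forward steps are phenol alkylations.

## Roads not taken

**Alternative 1:** Here ring A is the ring made last. The C4a–C8a bond is cut, unfolding ring A into the open-chain triketo ester A1, methyl (8Z)-9-[4-(benzyloxy)phenyl]-2,4,8-trimethoxy-3,5,7-trioxonon-8-enoate. Under Mg(OMe)2 in methanol its C4a methylene would attack the terminal ester carbon and the new ring would aromatise to the α-methoxychalcone A2. Oxidative closure of ring C and hydrogenolysis would then lead to 12.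
- Merits: the fold follows the biosynthetic logic, every ring A oxygen arrives from the chain at its final level, no C–H oxidation is needed, and the symmetry of the new ring makes either ortho hydroxyl close ring C to the same flavone.
- Weak points: A1 contains three ketones, an ester, an enone and two methoxy-bearing carbons between carbonyls. No short sequence leads to it. It can close through other carbons, close through enol oxygen to a pyranone, or be cleaved by methoxide. A2 is a free, very electron-rich phloroglucinol ketone that is sensitive to air, and its oxidative cyclisation can also give an aurone.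
- Comparison: on paper this road needs fewer oxidation-level changes on ring A than the chosen plan, which must create two C–O bonds at C–H positions. The chosen plan sets against this a commercial ring A and a single uncertain step with a known fallback; here both the preparation of A1 and its folding are uncertain.

**Alternative 2:** Three bonds of ring C are cut (C4a–C4, C4–C3, O1–C2). Iodophenol A3 and alkyne A4 would be joined under carbonylative conditions with PdCl2(PPh3)2 in diethylamine, in a carbonylative Sonogashira coupling followed by addition of the phenol to the ynone, to give flavone A5.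
- Merits: it is highly convergent, the C5 oxygen is in place from the start, and benzyl ethers are removed by neutral hydrogenolysis, which is gentler on the methyl ethers than a Lewis acid.
- Weak points: A5 has no oxygen at C3, so the 3-methoxy group would need two further steps on a crowded flavone (epoxidation to the flavonol, then methylation). A3 is a hexasubstituted benzene that must be built in several steps, including iodination of an oxidation-prone ring. Oxidative addition and carbonyl insertion at an aryl iodide with two ortho substituents and five donors are slow, so direct coupling without carbonylation and five-membered closure to an aurone compete.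
- Comparison: this road is more convergent and milder at the end. The chosen plan sets against it a 3-methoxy group installed before ring closure, a commercial ring A, and a lower total count once A3 and the C3 oxygenation are included.

**Alternative 3:** The C4–C4a and O1–C2 bonds are cut. The symmetric triol A6 and the α-methoxy β-keto ester A7 would be heated neat under inert gas in a thermal chromone condensation. The ester acylates the one free ring carbon and the neighbouring hydroxyl condenses with the ketone, giving A8; one hydrogenolysis then gives 12.
- Merits: both components carry every oxygen at its final level, the symmetry of A6 allows only one regioisomer, there is a single protecting group, and no oxidation step is needed. Counted from its two fragments this road is clearly shorter than the chosen plan.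
- Weak points: A6 is not commercial and is a very air-sensitive pentaoxygenated benzene; its preparation would cost more steps than the fusion saves. The fusion needs temperatures near 250 °C, which endanger the benzyl ether, the keto ester and the free product A8. Coumarin formation through the other condensation mode competes, and fully substituted phenols are poor partners in such fusions.
- Comparison: with A6 in hand this would be the more direct route. The chosen plan sets against it mild temperatures, stable protected intermediates and a bench-stable commercial ring A, at the price of one unproven step.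

Key step: step 6

Assumption: diketone 6 is drawn in the diketo form although it should exist largely as its chelated enol; diketone 8 is racemic at its central carbon, and that center becomes sp2 in step 6.

## Route

Step 1
Reactants: 1 acetosyringone [1-(4-hydroxy-3,5-dimethoxyphenyl)ethanone]; 2 2-bromopropane
Product: 3 1-(4-isopropoxy-3,5-dimethoxyphenyl)ethanone
Conditions: K2CO3, DMF, 70 °C
Reagents that add atoms: none
Why: Williamson ether synthesis: the phenoxide of 1, made acidic by the para acetyl group, displaces bromide from the secondary halide; an excess of 2 makes up for loss by elimination, and carbonate does not alkylate the methyl ketone.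

Step 2
Reactants: 4 methyl 4-hydroxybenzoate; 2 2-bromopropane
Product: 5 methyl 4-isopropoxybenzoate
Conditions: K2CO3, DMF, 70 °C
Reagents that add atoms: none
Why: Williamson ether synthesis on an unhindered, acidic phenol; the methyl ester is inert to K2CO3 in DMF.

Step 3
Reactants: 3 1-(4-isopropoxy-3,5-dimethoxyphenyl)ethanone; 5 methyl 4-isopropoxybenzoate
Product: 6 1-(4-isopropoxy-3,5-dimethoxyphenyl)-3-(4-isopropoxyphenyl)propane-1,3-dione
Conditions: NaH, THF, reflux; then aq. HCl
Reagents that add atoms: none
Why: Crossed Claisen condensation: the sodium enolate of methyl ketone 3 acylates the non-enolisable ester 5, and deprotonation of the product diketone drives the equilibrium; this is the standard route to dibenzoylmethanes, and aryl isopropyl ethers are inert to NaH.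

Step 4
Reactants: 6 1-(4-isopropoxy-3,5-dimethoxyphenyl)-3-(4-isopropoxyphenyl)propane-1,3-dione
Product: 7 2-diazo-1-(4-isopropoxy-3,5-dimethoxyphenyl)-3-(4-isopropoxyphenyl)propane-1,3-dione
Conditions: p-ABSA, Et3N, MeCN, 0 °C to rt
Reagents that add atoms: 4-acetamidobenzenesulfonyl azide (p-ABSA), CC(=O)Nc1ccc(cc1)S(=O)(=O)N=[N+]=[N-]
Why: Regitz diazo transfer: Et3N deprotonates the acidic methylene of the 1,3-diketone, which takes up the terminal N2 of the sulfonyl azide and releases the sulfonamide; no other group in 6 reacts.

Step 5
Reactants: 7 2-diazo-1-(4-isopropoxy-3,5-dimethoxyphenyl)-3-(4-isopropoxyphenyl)propane-1,3-dione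
Product: 8 rac-1-(4-isopropoxy-3,5-dimethoxyphenyl)-3-(4-isopropoxyphenyl)-2-methoxypropane-1,3-dione
Conditions: Rh2(OAc)4 (2 mol %), MeOH (10 equiv), (CH2Cl)2, 70 °C
Reagents that add atoms: methanol, CO
Why: Rhodium carbenoid O–H insertion: Rh2(OAc)4 turns the diazo diketone into an electrophilic carbenoid, methanol adds to give an oxonium ylide, and a proton shift gives the α-methoxy diketone; the new stereocenter forms without control (racemic) and is erased in step 6.

Step 6
Reactants: 8 rac-1-(4-isopropoxy-3,5-dimethoxyphenyl)-3-(4-isopropoxyphenyl)-2-methoxypropane-1,3-dione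
Product: 9 7-isopropoxy-2-(4-isopropoxyphenyl)-3,6,8-trimethoxy-4H-chromen-4-one (7,4'-diisopropoxy-3,6,8-trimethoxyflavone)
Conditions: graphite anode, Pt cathode, undivided cell, constant current (2.2 F mol−1), nBu4NPF6, 1,1,1,3,3,3-hexafluoropropan-2-ol (HFIP), rt
Reagents that add atoms: none
Why: Proposed new method: the trialkoxybenzoyl ring of 8 is the most easily oxidised part of the molecule (three alkoxy donors against one on ring B, and a dicarbonyl that stays in its hard-to-oxidise neutral keto form without base), so the anode should remove one electron from it, and HFIP should keep the radical cation alive long enough to be trapped. The oxygen of the ring B carbonyl, or of its enol, then attacks the ortho C–H carbon, which is ortho to one methoxy group and para to the other and so carries much of the positive charge; loss of a second electron and two protons gives the aromatic pyranone while HFIP is reduced to H2 at the cathode. The closest known reaction type is the anodic dehydrogenative C–O cyclisation of arenes bearing a tethered oxygen nucleophile, as in the lactonisation of biaryl-2-carboxylic acids to benzocoumarins; a 1,3-diketone oxygen has not been used in this way to close a chromone. Ring C closes as a six-membered ring by attack of O1 on C8a (6-exo with respect to the C8a–C8 bond that takes up the charge); the only other closure, at the ipso carbon, would give a strained five-membered spiro ring. No stereocenter is formed, and the one in 8 disappears as C3 becomes sp2. The step needs ring A to be oxidised before ring B and before the dicarbonyl, which the donor count and the absence of base secure, and it needs a single site of attack, which the mirror symmetry of the syringyl ring secures because both ortho positions give the same product. Over-oxidation of 9 is limited by passing only slightly more than two faradays per mole.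

Step 7
Reactants: 9 7-isopropoxy-2-(4-isopropoxyphenyl)-3,6,8-trimethoxy-4H-chromen-4-one
Product: 11 5-hydroxy-7-isopropoxy-2-(4-isopropoxyphenyl)-3,6,8-trimethoxy-4H-chromen-4-one, via C5 trifluoroacetate 10 (not isolated)
Conditions: [RuCl2(p-cymene)]2 (5 mol %), PhI(OCOCF3)2, TFA/TFAA, 60 °C; then H2O, rt
Reagents that add atoms: [bis(trifluoroacetoxy)iodo]benzene, O=C(OI(OC(=O)C(F)(F)F)c1ccccc1)C(F)(F)F
Why: Ketone-directed C–H oxygenation with a divalent ruthenium catalyst, a reaction established for C5 of flavones and chromones: the C4 carbonyl binds ruthenium and delivers it to the peri C5–H, the only C–H of ring A, forming a five-membered ruthenacycle that PhI(OCOCF3)2 oxidises and that releases aryl trifluoroacetate 10. Water hydrolyses 10 to the chelated phenol 11; methyl and isopropyl aryl ethers should tolerate TFA at this temperature.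

Step 8
Reactants: 11 5-hydroxy-7-isopropoxy-2-(4-isopropoxyphenyl)-3,6,8-trimethoxy-4H-chromen-4-one
Product: 12 5,7-dihydroxy-2-(4-hydroxyphenyl)-3,6,8-trimethoxy-4H-chromen-4-one (target)
Conditions: BCl3, CH2Cl2, −78 to 0 °C; then H2O
Reagents that add atoms: none
Why: Lewis-acid ether dealkylation: BCl3 cleaves secondary alkyl aryl ethers at low temperature because the isopropyl group leaves with carbocation character, while methyl aryl ethers react much more slowly; holding the temperature at or below 0 °C is meant to protect the C3 and C6 methyl ethers beside the boron chelate at O5 and the C4 carbonyl.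

## Compound list

1 | acetosyringone, 1-(4-hydroxy-3,5-dimethoxyphenyl)ethanone | CC(=O)c1cc(OC)c(O)c(OC)c1 | starting material
2 | 2-bromopropane | CC(C)Br | starting material
3 | 1-(4-isopropoxy-3,5-dimethoxyphenyl)ethanone | CC(=O)c1cc(OC)c(OC(C)C)c(OC)c1 | intermediate
4 | methyl 4-hydroxybenzoate | COC(=O)c1ccc(O)cc1 | starting material
5 | methyl 4-isopropoxybenzoate | COC(=O)c1ccc(OC(C)C)cc1 | intermediate
6 | 1-(4-isopropoxy-3,5-dimethoxyphenyl)-3-(4-isopropoxyphenyl)propane-1,3-dione | COc1cc(C(=O)CC(=O)c2ccc(OC(C)C)cc2)cc(OC)c1OC(C)C | intermediate
7 | 2-diazo-1-(4-isopropoxy-3,5-dimethoxyphenyl)-3-(4-isopropoxyphenyl)propane-1,3-dione | COc1cc(C(=O)C(=[N+]=[N-])C(=O)c2ccc(OC(C)C)cc2)cc(OC)c1OC(C)C | intermediate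
8 | rac-1-(4-isopropoxy-3,5-dimethoxyphenyl)-3-(4-isopropoxyphenyl)-2-methoxypropane-1,3-dione | COc1cc(C(=O)C(OC)C(=O)c2ccc(OC(C)C)cc2)cc(OC)c1OC(C)C | intermediate
9 | 7-isopropoxy-2-(4-isopropoxyphenyl)-3,6,8-trimethoxy-4H-chromen-4-one | COc1cc2c(=O)c(OC)c(-c3ccc(OC(C)C)cc3)oc2c(OC)c1OC(C)C | intermediate
10 | 7-isopropoxy-2-(4-isopropoxyphenyl)-3,6,8-trimethoxy-4-oxo-4H-chromen-5-yl trifluoroacetate | COc1c(OC(=O)C(F)(F)F)c2c(=O)c(OC)c(-c3ccc(OC(C)C)cc3)oc2c(OC)c1OC(C)C | intermediate (not isolated)
11 | 5-hydroxy-7-isopropoxy-2-(4-isopropoxyphenyl)-3,6,8-trimethoxy-4H-chromen-4-one | COc1c(O)c2c(=O)c(OC)c(-c3ccc(OC(C)C)cc3)oc2c(OC)c1OC(C)C | intermediate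
12 | 5,7-dihydroxy-2-(4-hydroxyphenyl)-3,6,8-trimethoxy-4H-chromen-4-one | COc1c(O)c(OC)c2oc(-c3ccc(O)cc3)c(OC)c(=O)c2c1O | target

## Step count and least certain steps

Total steps: 8. Longest linear sequence: 7 (steps 1 and 3 to 8 from acetosyringone; steps 2 and 3 to 8 from methyl 4-hydroxybenzoate are equally long).

**Step 6 (key step, proposed new method).** The radical cation may be consumed by paths other than ring closure, because a neutral carbonyl oxygen is a weak nucleophile. The competing processes are loss of the isopropyl group from the oxidised ring, oxidation at the doubly activated C–H between the carbonyls, and further oxidation of the product, whose ring A is not much harder to oxidise than that of 8.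

Fallback with known chemistry, from 3 back to 9: ketone 3 would be brominated on the ring with NBS in MeCN, at the position ortho to the acetyl group, which is ortho and para to the two methoxy groups, giving 1-(2-bromo-4-isopropoxy-3,5-dimethoxyphenyl)ethanone F1. Claisen condensation with 5 under the conditions of step 3 would give 1-(2-bromo-4-isopropoxy-3,5-dimethoxyphenyl)-3-(4-isopropoxyphenyl)propane-1,3-dione F2. Diazo transfer as in step 4 would give 1-(2-bromo-4-isopropoxy-3,5-dimethoxyphenyl)-2-diazo-3-(4-isopropoxyphenyl)propane-1,3-dione F3, and Rh2(OAc)4-catalysed insertion into methanol as in step 5 would give rac-1-(2-bromo-4-isopropoxy-3,5-dimethoxyphenyl)-3-(4-isopropoxyphenyl)-2-methoxypropane-1,3-dione F4. A copper-catalysed intramolecular O-arylation of the diketone enolate (CuI, 1,10-phenanthroline, K2CO3, DMF, 100 °C; Ullmann type, well known for 2-haloaryl 1,3-diketones) would then form the same O1–C8a bond and return to 9.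

**Step 7.** The hypervalent iodine oxidant may attack the electron-rich ring A by single-electron transfer faster than ruthenium inserts into C5–H. The metalation is slowed by the C6 methoxy group beside that C–H, and acid may partly cleave the isopropyl ethers, exposing phenols to the oxidant.

Fallback, from 9 back to 11: electrophilic bromination of 9 with NBS in MeCN should go to C5, the only free position of ring A, activated by the ortho C6 and para C8 methoxy groups (C3 is blocked), giving 5-bromo-7-isopropoxy-2-(4-isopropoxyphenyl)-3,6,8-trimethoxy-4H-chromen-4-one F5. Miyaura borylation (B2pin2, PdCl2(dppf), KOAc, dioxane, 90 °C) would give the boronate 7-isopropoxy-2-(4-isopropoxyphenyl)-3,6,8-trimethoxy-5-(4,4,5,5-tetramethyl-1,3,2-dioxaborolan-2-yl)-4H-chromen-4-one F6, and oxidation with NaBO3·4H2O in THF/H2O would give 11.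

**Step 5.** Nitrogen loss from the stabilised diazo diketone may be sluggish, and at the temperature needed aroyl migration (Wolff-type rearrangement) may compete with capture of the carbenoid by methanol.

Fallback, from 6 directly to 8: α-methoxylation of the 1,3-diketone with iodosylbenzene (PhIO) and BF3·OEt2 in methanol, a known α-functionalisation of β-dicarbonyl compounds. The enol attacks the trivalent iodine, and methanol displaces iodobenzene from the α-carbon. This also removes the diazo step and makes no compound outside the route.

**Step 8.** Boron bound to O5 and the C4 carbonyl sits next to the C6 and C3 methoxy groups, so one of these methyl groups may be lost by chelation-assisted demethylation while the isopropyl ethers are cleaved.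

Fallback, from 9 to 12, moving the dealkylation ahead of the C5 oxygenation so that no O5 chelate exists when BCl3 is used:
- BCl3 on 9 would give 7-hydroxy-2-(4-hydroxyphenyl)-3,6,8-trimethoxy-4H-chromen-4-one F7.
- Ac2O and pyridine would give the diacetate 4-(7-acetoxy-3,6,8-trimethoxy-4-oxo-4H-chromen-2-yl)phenyl acetate F8.
- The ruthenium-catalysed hydroxylation of step 7 would give, through the C5 trifluoroacetate 4-(7-acetoxy-3,6,8-trimethoxy-4-oxo-5-(trifluoroacetoxy)-4H-chromen-2-yl)phenyl acetate F9 (not isolated), the phenol 4-(7-acetoxy-5-hydroxy-3,6,8-trimethoxy-4-oxo-4H-chromen-2-yl)phenyl acetate F10.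
- Acid methanolysis (HCl, MeOH) of the two acetates would give 12.

## Further compounds

F1 | step 6 | 1-(2-bromo-4-isopropoxy-3,5-dimethoxyphenyl)ethanone | CC(=O)c1cc(OC)c(OC(C)C)c(OC)c1Br
F2 | step 6 | 1-(2-bromo-4-isopropoxy-3,5-dimethoxyphenyl)-3-(4-isopropoxyphenyl)propane-1,3-dione | COc1cc(C(=O)CC(=O)c2ccc(OC(C)C)cc2)c(Br)c(OC)c1OC(C)C
F3 | step 6 | 1-(2-bromo-4-isopropoxy-3,5-dimethoxyphenyl)-2-diazo-3-(4-isopropoxyphenyl)propane-1,3-dione | COc1cc(C(=O)C(=[N+]=[N-])C(=O)c2ccc(OC(C)C)cc2)c(Br)c(OC)c1OC(C)C
F4 | step 6 | rac-1-(2-bromo-4-isopropoxy-3,5-dimethoxyphenyl)-3-(4-isopropoxyphenyl)-2-methoxypropane-1,3-dione | COc1cc(C(=O)C(OC)C(=O)c2ccc(OC(C)C)cc2)c(Br)c(OC)c1OC(C)C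
F5 | step 7 | 5-bromo-7-isopropoxy-2-(4-isopropoxyphenyl)-3,6,8-trimethoxy-4H-chromen-4-one | COc1c(Br)c2c(=O)c(OC)c(-c3ccc(OC(C)C)cc3)oc2c(OC)c1OC(C)C
F6 | step 7 | 7-isopropoxy-2-(4-isopropoxyphenyl)-3,6,8-trimethoxy-5-(4,4,5,5-tetramethyl-1,3,2-dioxaborolan-2-yl)-4H-chromen-4-one | COc1c(B4OC(C)(C)C(C)(C)O4)c2c(=O)c(OC)c(-c3ccc(OC(C)C)cc3)oc2c(OC)c1OC(C)C
F0 | step 5 | none | none
F7 | step 8 | 7-hydroxy-2-(4-hydroxyphenyl)-3,6,8-trimethoxy-4H-chromen-4-one | COc1cc2c(=O)c(OC)c(-c3ccc(O)cc3)oc2c(OC)c1O
F8 | step 8 | 4-(7-acetoxy-3,6,8-trimethoxy-4-oxo-4H-chromen-2-yl)phenyl acetate | COc1cc2c(=O)c(OC)c(-c3ccc(OC(C)=O)cc3)oc2c(OC)c1OC(C)=O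
F9 | step 8 | 4-(7-acetoxy-3,6,8-trimethoxy-4-oxo-5-(trifluoroacetoxy)-4H-chromen-2-yl)phenyl acetate | COc1c(OC(=O)C(F)(F)F)c2c(=O)c(OC)c(-c3ccc(OC(C)=O)cc3)oc2c(OC)c1OC(C)=O
F10 | step 8 | 4-(7-acetoxy-5-hydroxy-3,6,8-trimethoxy-4-oxo-4H-chromen-2-yl)phenyl acetate | COc1c(O)c2c(=O)c(OC)c(-c3ccc(OC(C)=O)cc3)oc2c(OC)c1OC(C)=O
A1 | alternative 1 | methyl (8Z)-9-[4-(benzyloxy)phenyl]-2,4,8-trimethoxy-3,5,7-trioxonon-8-enoate | COC(=O)C(OC)C(=O)C(OC)C(=O)CC(=O)/C(OC)=C/c1ccc(OCc2ccccc2)cc1
A2 | alternative 1 | (Z)-3-[4-(benzyloxy)phenyl]-2-methoxy-1-(2,4,6-trihydroxy-3,5-dimethoxyphenyl)prop-2-en-1-one | COc1c(O)c(OC)c(O)c(C(=O)/C(OC)=C/c2ccc(OCc3ccccc3)cc2)c1O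
A3 | alternative 2 | 3,5-bis(benzyloxy)-2-iodo-4,6-dimethoxyphenol | COc1c(O)c(I)c(OCc2ccccc2)c(OC)c1OCc1ccccc1
A4 | alternative 2 | 1-(benzyloxy)-4-ethynylbenzene | C#Cc1ccc(OCc2ccccc2)cc1
A5 | alternative 2 | 5,7-bis(benzyloxy)-2-[4-(benzyloxy)phenyl]-6,8-dimethoxy-4H-chromen-4-one | COc1c(OCc2ccccc2)c(OC)c2oc(-c3ccc(OCc4ccccc4)cc3)cc(=O)c2c1OCc1ccccc1
A6 | alternative 3 | 2,4-dimethoxybenzene-1,3,5-triol | COc1c(O)cc(O)c(OC)c1O
A7 | alternative 3 | ethyl 3-[4-(benzyloxy)phenyl]-2-methoxy-3-oxopropanoate | CCOC(=O)C(OC)C(=O)c1ccc(OCc2ccccc2)cc1
A8 | alternative 3 | 2-[4-(benzyloxy)phenyl]-5,7-dihydroxy-3,6,8-trimethoxy-4H-chromen-4-one | COc1c(O)c(OC)c2oc(-c3ccc(OCc4ccccc4)cc3)c(OC)c(=O)c2c1O
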